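**Plan**
- Retrosynthesis: first cut the bond from flavone C6 to the benzylic CH2 (Negishi coupling of a 6-iodoluteolin derivative with a cyclohexylmethylzinc); then cut the two carbocycle bonds CH(CH2Ar)–CMe2 and CH2–CH2 together in a [4+2] sense.
- Enabling feature: in the cyclohexane the carbinol carbon is 1,4 to the CMe2 carbon and the CH(CH2Ar) carbon is 1,2 to it. The ring is therefore the adduct of a 2-silyloxy-1-alkyl diene and α-methylacrolein with both directing effects matched. The formyl group is the activating helper (later reduced to the second methyl), and the enol ether left in the ring marks the carbon that receives the exocyclic methylene.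
- Forward order: Wittig enone, siloxydiene, catalytic asymmetric Diels–Alder (carbocycle), CHO to CH3, α-methylenation, ketone reduction, protecting-group and iodide adjustment. The flavone is taken intact from luteolin (silylation, C6 iodination, acetylation). Union by Negishi coupling, then global deprotection.
- Stereochemistry: the CH(CH2Ar) centre comes from the chiral oxazaborolidinium catalyst in the Diels–Alder step (endo transition state). The carbinol centre, trans to the side chain, comes from reagent-controlled Corey–Bakshi–Shibata reduction.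

Key step: step 3

Assumption: the facial sense of the catalyst in step 3 is assigned from the usual model for α-substituted enals (B–O coordination, formyl C–H···O contact, s-trans enal, attack on the face remote from the shielding aryl group, formyl endo); the configuration of 6 follows from it.

**Step 1**
Reactants: 1 (tert-butyldimethylsilyloxy)acetaldehyde; 2 1-(triphenylphosphoranylidene)propan-2-one
Product: 3 (E)-5-[(tert-butyldimethylsilyl)oxy]pent-3-en-2-one
Conditions: CH2Cl2, rt
Reagents that add atoms: none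
Why: Wittig olefination with a stabilised ylide should give the (E)-enone selectively.

**Step 2**
Reactants: 3 (E)-5-[(tert-butyldimethylsilyl)oxy]pent-3-en-2-one
Product: 4 (E)-5-[(tert-butyldimethylsilyl)oxy]-2-[(triisopropylsilyl)oxy]penta-1,3-diene
Conditions: LDA, THF, −78 °C; then TIPSOTf, −78 to 0 °C
Reagents that add atoms: triisopropylsilyl trifluoromethanesulfonate, CC(C)[Si](C(C)C)(C(C)C)OS(=O)(=O)C(F)(F)F
Why: Kinetic α′-deprotonation of the methyl ketone and O-silylation of the cross-conjugated enolate (silyl enol ether formation) should give the 2-silyloxy diene with the (E)-alkene untouched.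

**Step 3**
Reactants: 4 (E)-5-[(tert-butyldimethylsilyl)oxy]-2-[(triisopropylsilyl)oxy]penta-1,3-diene; 5 methacrolein (2-methylprop-2-enal)
Product: 6 (1S,2R)-2-{[(tert-butyldimethylsilyl)oxy]methyl}-1-methyl-4-[(triisopropylsilyl)oxy]cyclohex-3-ene-1-carbaldehyde
Conditions: (S)-3,3-diphenyl-1-(o-tolyl)tetrahydro-1H,3H-pyrrolo[1,2-c][1,3,2]oxazaborole (20 mol%), Tf2NH (18 mol%), CH2Cl2, −78 to −40 °C
Reagents that add atoms: none
Why: This is a concerted, asynchronous, normal-demand [4+2] cycloaddition of a 2-silyloxy diene with an enal activated by a chiral cationic oxazaborolidine; the closest known reaction type is the catalytic enantioselective Diels–Alder reaction of 2-(triisopropylsilyloxy)-1,3-dienes with α-methylacrolein under the same catalyst class. The cyclohexene ring closes in an intermolecular [4π+2π] mode, suprafacial on both partners: the CH2 terminus of the diene (largest HOMO coefficient, next to the silyloxy carbon) bonds to the unsubstituted β-carbon of the enal and the CH2OTBS-bearing terminus bonds to the α-carbon. The CH(CH2OTBS) centre is controlled by the catalyst, which fixes the enal and shields one of its faces, together with the endo orientation of the formyl group and the fixed (E) geometry of the diene. The quaternary centre is set by the same elements but is of no consequence, because it becomes CMe2 in step 4. The step needs regioselectivity, endo selectivity, facial selectivity and cycloaddition instead of Mukaiyama-type addition. These should be secured by the matched 2-silyloxy ("para") and 1-alkyl ("ortho") directing effects, by the bulky TIPS group that disfavours silyl transfer, and by the low temperature.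

**Step 4**
Reactants: 6 (1S,2R)-2-{[(tert-butyldimethylsilyl)oxy]methyl}-1-methyl-4-[(triisopropylsilyl)oxy]cyclohex-3-ene-1-carbaldehyde
Product: 8 (R)-tert-butyl{[6,6-dimethyl-3-(triisopropylsilyloxy)cyclohex-2-en-1-yl]methoxy}dimethylsilane, via tosylhydrazone 7 (not isolated)
Conditions: TsNHNH2, THF, rt; then catecholborane, CHCl3, 0 °C; then NaOAc·3H2O, 60 °C
Reagents that add atoms: none
Why: Tosylhydrazone reduction (a mild Wolff–Kishner-type deoxygenation by hydroboration of C=N, sulfinate loss and N2 extrusion) should turn the non-enolisable neopentyl CHO into CH3 under near-neutral conditions that the TIPS enol ether and TBS ether tolerate; the quaternary stereocentre disappears and the catalyst-set CH centre is untouched.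

**Step 5**
Reactants: 8 (R)-tert-butyl{[6,6-dimethyl-3-(triisopropylsilyloxy)cyclohex-2-en-1-yl]methoxy}dimethylsilane
Product: 11 (S)-3-{[(tert-butyldimethylsilyl)oxy]methyl}-4,4-dimethyl-2-methylidenecyclohexan-1-one, via Mannich base 9 (not isolated), via methiodide 10 (not isolated)
Conditions: [CH2=NMe2]I, CH2Cl2, rt; NaHCO3 (aq) wash; MeI, CH2Cl2/MeOH, rt; then NaHCO3 (aq), rt
Reagents that add atoms: dimethyl(methylidene)ammonium iodide, C=[N+](C)C.[I-]
Why: Mannich reaction at the nucleophilic carbon of the regiodefined silyl enol ether, followed by quaternisation and E1cB loss of trimethylamine, should place the exocyclic methylene on the hindered α-carbon without affecting the adjacent stereocentre.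

**Step 6**
Reactants: 11 (S)-3-{[(tert-butyldimethylsilyl)oxy]methyl}-4,4-dimethyl-2-methylidenecyclohexan-1-one
Product: 12 (1S,3S)-3-{[(tert-butyldimethylsilyl)oxy]methyl}-4,4-dimethyl-2-methylidenecyclohexan-1-ol (OH trans to CH2OTBS)
Conditions: (R)-2-methyl-CBS-oxazaborolidine (0.5 equiv), catecholborane, toluene, −78 °C
Reagents that add atoms: none
Why: Corey–Bakshi–Shibata reduction under reagent control, with the methylidene-bearing carbon as the large group, should deliver hydride to give the (S)-carbinol trans to the side chain, the low temperature disfavouring conjugate reduction.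

**Step 7**
Reactants: 12 (1S,3S)-3-{[(tert-butyldimethylsilyl)oxy]methyl}-4,4-dimethyl-2-methylidenecyclohexan-1-ol
Product: 13 tert-butyl{[(1S,3S)-6,6-dimethyl-2-methylidene-3-(triisopropylsilyloxy)cyclohexyl]methoxy}dimethylsilane
Conditions: TIPSOTf, 2,6-lutidine, CH2Cl2, −78 to 0 °C
Reagents that add atoms: triisopropylsilyl trifluoromethanesulfonate, CC(C)[Si](C(C)C)(C(C)C)OS(=O)(=O)C(F)(F)F
Why: Silyl ether formation on the secondary allylic alcohol under buffered conditions installs a group that is not ionised by palladium and is orthogonal to the primary TBS ether.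

**Step 8**
Reactants: 13 tert-butyl{[(1S,3S)-6,6-dimethyl-2-methylidene-3-(triisopropylsilyloxy)cyclohexyl]methoxy}dimethylsilane
Product: 14 [(1S,3S)-6,6-dimethyl-2-methylidene-3-(triisopropylsilyloxy)cyclohexyl]methanol
Conditions: HF·pyridine, pyridine, THF, 0 °C
Reagents that add atoms: none
Why: Selective desilylation: the primary TBS ether is cleaved by buffered fluoride much faster than the hindered secondary TIPS ether.

**Step 9**
Reactants: 14 [(1S,3S)-6,6-dimethyl-2-methylidene-3-(triisopropylsilyloxy)cyclohexyl]methanol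
Product: 15 {[(1S,3S)-3-(iodomethyl)-4,4-dimethyl-2-methylidenecyclohexyl]oxy}triisopropylsilane
Conditions: PPh3, I2, imidazole, CH2Cl2, 0 °C to rt
Reagents that add atoms: iodine, II
Why: Appel-type iodination of the primary alcohol proceeds at the CH2 carbon only, so neither stereocentre is affected.

**Step 10**
Reactants: 16 luteolin
Product: 17 7,3′,4′-tri-O-(tert-butyldimethylsilyl)luteolin
Conditions: TBSCl (3.3 equiv), imidazole, DMF, 0 °C to rt
Reagents that add atoms: tert-butyldimethylsilyl chloride, CC(C)(C)[Si](C)(C)Cl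
Why: Selective phenol silylation: the 5-OH is hydrogen-bonded to the C4 carbonyl and is the least reactive, so the other three hydroxyls should be protected first.

**Step 11**
Reactants: 17 7,3′,4′-tri-O-(tert-butyldimethylsilyl)luteolin
Product: 18 6-iodo-7,3′,4′-tri-O-(tert-butyldimethylsilyl)luteolin
Conditions: BnMe3N·ICl2 (1.05 equiv), CaCO3, CH2Cl2/MeOH, rt
Reagents that add atoms: benzyltrimethylammonium dichloroiodate, C[N+](C)(C)Cc1ccccc1.Cl[I-]Cl
Why: Electrophilic aromatic iodination of ring A, which the chelated free 5-OH should direct to its ortho position C6 in preference to C8.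

**Step 12**
Reactants: 18 6-iodo-7,3′,4′-tri-O-(tert-butyldimethylsilyl)luteolin
Product: 19 5-O-acetyl-6-iodo-7,3′,4′-tri-O-(tert-butyldimethylsilyl)luteolin
Conditions: Ac2O, Et3N, DMAP (cat.), CH2Cl2, rt
Reagents that add atoms: acetic anhydride, CC(=O)OC(C)=O
Why: DMAP-catalysed acylation masks the acidic 5-OH with a small group so that it cannot protonate the organozinc in the coupling.

**Step 13**
Reactants: 15 {[(1S,3S)-3-(iodomethyl)-4,4-dimethyl-2-methylidenecyclohexyl]oxy}triisopropylsilane; 19 5-O-acetyl-6-iodo-7,3′,4′-tri-O-(tert-butyldimethylsilyl)luteolin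
Product: 21 5-O-acetyl-7,3′,4′-tri-O-(tert-butyldimethylsilyl)-O-(triisopropylsilyl) derivative of the target, via alkylzinc iodide 20 (not isolated)
Conditions: Zn dust, LiCl, THF, 40 °C; decant from Zn; then 19, Pd(OAc)2 (5 mol%), SPhos (10 mol%), THF/NMP, 50 °C
Reagents that add atoms: none
Why: Zinc insertion into the primary iodide followed by Negishi coupling; the bulky electron-rich biarylphosphine on zerovalent palladium (formed in situ from Pd(OAc)2) should allow oxidative addition at the di-ortho-substituted aryl iodide and fast reductive elimination of the primary alkyl group, and the flavone carbonyl, acetate and silyl ethers are inert to the organozinc.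

**Step 14**
Reactants: 21 5-O-acetyl-7,3′,4′-tri-O-(tert-butyldimethylsilyl)-O-(triisopropylsilyl) derivative of the target
Product: 22 target
Conditions: TBAF, THF, 0 °C to rt; then K2CO3, MeOH, rt, under argon
Reagents that add atoms: none
Why: Fluoride desilylation of all four silyl ethers and mild methanolysis of the phenolic acetate avoid acid throughout, which would cyclise a phenol onto the exocyclic alkene or ionise the allylic alcohol.

**Compound list**
1 | (tert-butyldimethylsilyloxy)acetaldehyde | O=CCO[Si](C)(C)C(C)(C)C | starting material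
2 | 1-(triphenylphosphoranylidene)propan-2-one | CC(=O)C=P(c1ccccc1)(c1ccccc1)c1ccccc1 | starting material
3 | (E)-5-[(tert-butyldimethylsilyl)oxy]pent-3-en-2-one | CC(=O)/C=C/CO[Si](C)(C)C(C)(C)C | intermediate
4 | (E)-5-[(tert-butyldimethylsilyl)oxy]-2-[(triisopropylsilyl)oxy]penta-1,3-diene | C=C(O[Si](C(C)C)(C(C)C)C(C)C)/C=C/CO[Si](C)(C)C(C)(C)C | intermediate
5 | methacrolein | C=C(C)C=O | starting material
6 | (1S,2R)-2-{[(tert-butyldimethylsilyl)oxy]methyl}-1-methyl-4-[(triisopropylsilyl)oxy]cyclohex-3-ene-1-carbaldehyde | CC(C)[Si](C(C)C)(C(C)C)OC1=C[C@@H](CO[Si](C)(C)C(C)(C)C)[C@@](C)(C=O)CC1 | intermediate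
7 | (E)-N-tosylhydrazone of 6 | CC(C)[Si](C(C)C)(C(C)C)OC1=C[C@@H](CO[Si](C)(C)C(C)(C)C)[C@@](C)(/C=N/NS(=O)(=O)c2ccc(C)cc2)CC1 | intermediate
8 | (R)-tert-butyl{[6,6-dimethyl-3-(triisopropylsilyloxy)cyclohex-2-en-1-yl]methoxy}dimethylsilane | CC(C)[Si](C(C)C)(C(C)C)OC1=C[C@@H](CO[Si](C)(C)C(C)(C)C)C(C)(C)CC1 | intermediate
9 | (3R)-3-{[(tert-butyldimethylsilyl)oxy]methyl}-2-[(dimethylamino)methyl]-4,4-dimethylcyclohexan-1-one (epimers at C2) | CN(C)CC1C(=O)CCC(C)(C)[C@@H]1CO[Si](C)(C)C(C)(C)C | intermediate
10 | N-methyl quaternary ammonium iodide of 9 | C[N+](C)(C)CC1C(=O)CCC(C)(C)[C@@H]1CO[Si](C)(C)C(C)(C)C.[I-] | intermediate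
11 | (S)-3-{[(tert-butyldimethylsilyl)oxy]methyl}-4,4-dimethyl-2-methylidenecyclohexan-1-one | C=C1[C@@H](CO[Si](C)(C)C(C)(C)C)C(C)(C)CCC1=O | intermediate
12 | (1S,3S)-3-{[(tert-butyldimethylsilyl)oxy]methyl}-4,4-dimethyl-2-methylidenecyclohexan-1-ol | C=C1[C@@H](CO[Si](C)(C)C(C)(C)C)C(C)(C)CC[C@@H]1O | intermediate
13 | tert-butyl{[(1S,3S)-6,6-dimethyl-2-methylidene-3-(triisopropylsilyloxy)cyclohexyl]methoxy}dimethylsilane | C=C1[C@@H](CO[Si](C)(C)C(C)(C)C)C(C)(C)CC[C@@H]1O[Si](C(C)C)(C(C)C)C(C)C | intermediate
14 | [(1S,3S)-6,6-dimethyl-2-methylidene-3-(triisopropylsilyloxy)cyclohexyl]methanol | C=C1[C@@H](CO)C(C)(C)CC[C@@H]1O[Si](C(C)C)(C(C)C)C(C)C | intermediate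
15 | {[(1S,3S)-3-(iodomethyl)-4,4-dimethyl-2-methylidenecyclohexyl]oxy}triisopropylsilane | C=C1[C@@H](CI)C(C)(C)CC[C@@H]1O[Si](C(C)C)(C(C)C)C(C)C | intermediate
16 | luteolin, 2-(3,4-dihydroxyphenyl)-5,7-dihydroxy-4H-chromen-4-one | O=c1cc(-c2ccc(O)c(O)c2)oc2cc(O)cc(O)c12 | starting material
17 | 7,3′,4′-tri-O-(tert-butyldimethylsilyl)luteolin | O=c1cc(-c2ccc(O[Si](C)(C)C(C)(C)C)c(O[Si](C)(C)C(C)(C)C)c2)oc2cc(O[Si](C)(C)C(C)(C)C)cc(O)c12 | intermediate
18 | 6-iodo-7,3′,4′-tri-O-(tert-butyldimethylsilyl)luteolin | O=c1cc(-c2ccc(O[Si](C)(C)C(C)(C)C)c(O[Si](C)(C)C(C)(C)C)c2)oc2cc(O[Si](C)(C)C(C)(C)C)c(I)c(O)c12 | intermediate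
19 | 5-O-acetyl-6-iodo-7,3′,4′-tri-O-(tert-butyldimethylsilyl)luteolin | O=c1cc(-c2ccc(O[Si](C)(C)C(C)(C)C)c(O[Si](C)(C)C(C)(C)C)c2)oc2cc(O[Si](C)(C)C(C)(C)C)c(I)c(OC(C)=O)c12 | intermediate
20 | {[(1S,3S)-6,6-dimethyl-2-methylidene-3-(triisopropylsilyloxy)cyclohexyl]methyl}zinc iodide | C=C1[C@@H](C[Zn]I)C(C)(C)CC[C@@H]1O[Si](C(C)C)(C(C)C)C(C)C | intermediate
21 | 5-O-acetyl-7,3′,4′-tri-O-(tert-butyldimethylsilyl)-O-(triisopropylsilyl) derivative of the target | C=C1[C@@H](Cc2c(O[Si](C)(C)C(C)(C)C)cc3oc(-c4ccc(O[Si](C)(C)C(C)(C)C)c(O[Si](C)(C)C(C)(C)C)c4)cc(=O)c3c2OC(C)=O)C(C)(C)CC[C@@H]1O[Si](C(C)C)(C(C)C)C(C)C | intermediate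
22 | target | C=C1[C@@H](Cc2c(O)cc3oc(-c4ccc(O)c(O)c4)cc(=O)c3c2O)C(C)(C)CC[C@@H]1O | target

**Step count**
Total: 14 steps. Longest linear sequence: 11 steps (steps 1–9, 13, 14).

**Steps most likely to fail**

Step 3. The enantiopurity may erode through incomplete endo selectivity, because the exo adduct becomes the enantiomer once the quaternary centre is levelled in step 4; a stepwise Mukaiyama–Michael addition may also compete with cycloaddition. The fallback sets out from 3 and makes the same two ring bonds by a Robinson annulation in which isobutyraldehyde brings both methyl groups. Michael addition of isobutyraldehyde to 3 under a chiral primary amine salt (9-amino-9-deoxy-epi-cinchona alkaloid, the pseudo-enantiomer that gives the (R) adduct, toluene, rt) should give (R)-3-{[(tert-butyldimethylsilyl)oxy]methyl}-2,2-dimethyl-5-oxohexanal F1. Intramolecular aldol condensation (KOH, MeOH, 0 °C) should close it to (R)-5-{[(tert-butyldimethylsilyl)oxy]methyl}-4,4-dimethylcyclohex-2-en-1-one F2. Kinetic α′-enolisation (LDA, THF, −78 °C) and Mannich trapping with [CH2=NMe2]I should give the α′-(dimethylaminomethyl) enone F3. Hydrogenation of the ring alkene (H2, Pd/C, EtOAc) then gives 9, where the route is rejoined and continues with the quaternisation and elimination of step 5.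

Step 13. Oxidative addition and transmetalation at the iodide flanked by two ortho oxygen substituents may be slow, so that β-hydride elimination from the alkylpalladium or protodezincation of 20 takes over. The fallback sets out from 15 and 18 and uses boron in place of zinc, which also makes step 12 unnecessary. Iodine–lithium exchange on 15 (t-BuLi, Et2O, −78 °C) should give the alkyllithium F4, which is trapped with 9-methoxy-9-borabicyclo[3.3.1]nonane as the lithium B-alkyl-B-methoxy borinate F5. B-alkyl Suzuki–Miyaura coupling with the unprotected iodide 18 (PdCl2(dppf), K3PO4 (aq), DMF/THF, rt to 50 °C) should give the 7,3′,4′-tri-O-(tert-butyldimethylsilyl)-O-(triisopropylsilyl) derivative F6 of the target. Desilylation with TBAF as in step 14 returns the route at 22.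

Step 6. Facial selectivity may be poor if the catalyst and the substrate bias are mismatched, and the borane may reduce the s-cis enone in a conjugate sense. The fallback sets out from 11 and uses substrate control followed by inversion. Luche reduction (NaBH4, CeCl3·7H2O, MeOH, −78 °C) is expected, by hydride delivery anti to the pseudoaxial CH2OTBS group, to give mainly the cis alcohol (1R,3S)-3-{[(tert-butyldimethylsilyl)oxy]methyl}-4,4-dimethyl-2-methylidenecyclohexan-1-ol F7. Mitsunobu inversion (4-nitrobenzoic acid, PPh3, diisopropyl azodicarboxylate, THF, 0 °C) should give the trans 4-nitrobenzoate F8. Methanolysis (K2CO3, MeOH, rt) returns the route at 12. Should the Luche reduction give 12 directly, the inversion is omitted.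

**Further compounds**
F1 | step 3 | (R)-3-{[(tert-butyldimethylsilyl)oxy]methyl}-2,2-dimethyl-5-oxohexanal | CC(=O)C[C@@H](CO[Si](C)(C)C(C)(C)C)C(C)(C)C=O
F2 | step 3 | (R)-5-{[(tert-butyldimethylsilyl)oxy]methyl}-4,4-dimethylcyclohex-2-en-1-one | O=C1C=CC(C)(C)[C@H](CO[Si](C)(C)C(C)(C)C)C1
F3 | step 3 | (5R)-5-{[(tert-butyldimethylsilyl)oxy]methyl}-6-[(dimethylamino)methyl]-4,4-dimethylcyclohex-2-en-1-one | CN(C)CC1C(=O)C=CC(C)(C)[C@@H]1CO[Si](C)(C)C(C)(C)C
F4 | step 13 | {[(1S,3S)-6,6-dimethyl-2-methylidene-3-(triisopropylsilyloxy)cyclohexyl]methyl}lithium | C=C1[C@@H](C[Li])C(C)(C)CC[C@@H]1O[Si](C(C)C)(C(C)C)C(C)C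
F5 | step 13 | lithium B-{[(1S,3S)-6,6-dimethyl-2-methylidene-3-(triisopropylsilyloxy)cyclohexyl]methyl}-B-methoxy-9-borabicyclo[3.3.1]nonan-9-uide | C=C1[C@@H](C[B-]2(OC)C3CCCC2CCC3)C(C)(C)CC[C@@H]1O[Si](C(C)C)(C(C)C)C(C)C.[Li+]
F6 | step 13 | 7,3′,4′-tri-O-(tert-butyldimethylsilyl)-O-(triisopropylsilyl) derivative of the target | C=C1[C@@H](Cc2c(O[Si](C)(C)C(C)(C)C)cc3oc(-c4ccc(O[Si](C)(C)C(C)(C)C)c(O[Si](C)(C)C(C)(C)C)c4)cc(=O)c3c2O)C(C)(C)CC[C@@H]1O[Si](C(C)C)(C(C)C)C(C)C
F7 | step 6 | (1R,3S)-3-{[(tert-butyldimethylsilyl)oxy]methyl}-4,4-dimethyl-2-methylidenecyclohexan-1-ol | C=C1[C@@H](CO[Si](C)(C)C(C)(C)C)C(C)(C)CC[C@H]1O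
F8 | step 6 | (1S,3S)-3-{[(tert-butyldimethylsilyl)oxy]methyl}-4,4-dimethyl-2-methylidenecyclohexyl 4-nitrobenzoate | C=C1[C@@H](CO[Si](C)(C)C(C)(C)C)C(C)(C)CC[C@@H]1OC(=O)c2ccc(cc2)[N+](=O)[O-]
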